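**Retrosynthetic overview**

1. Target 22 comes from tricyclic enedione 14 by late oxygenation: C-4 acylation of diol 21, osmylation of C4=C5 anti to the C-3 angelate, allylic oxidation at C-11, C-9 methyl via an enol triflate, and C-3 by CBS reduction.
2. Key disconnection: C6–C7 and C2–C8 of 14 are cut together. This opens the seven-membered ring and the cyclobutane and leads to monocyclic cyclohexenone 10, which carries a 6-methyl-3-oxohept-5-en-2-yl chain.
3. Enabling feature: C-2 and C-6, the two ends of the C2–C6 bridge of the seven-membered ring, are the α′- and γ-positions of one ketone at C-3 (across C4=C5). C-7 and C-8, two adjacent cyclobutane CH carbons, are the β- and α-carbons of a cyclohex-2-enone once C-9 is a carbonyl. The dienolate therefore adds C-6 to C-7, and the C-8 enolate so formed is coupled oxidatively with the C-2 enolate.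
4. 10 comes from α-prenylation and oxidation of aldehyde 8, which comes from an aldol condensation after an organocatalytic Michael addition of aldehyde 4 to methyl vinyl ketone (this sets C-1, the only stereocentre carried into the key step).
5. Ring order: six-membered ring (step 4), then seven-membered ring and cyclobutane in one operation (step 8).

Key step: step 8

Remark on the chemistry: the methyl-bearing side-chain carbon (later C-2) is carried as an epimer mixture from racemic 1, because it becomes a planar enolate carbon in step 8. Locants C-1 to C-11 are those of the tricyclo[5.4.0.0^2,8]undecane skeleton of the target and are used for the matching atoms of all intermediates: C-1 bridgehead next to the C-11 ketone, C-2 quaternary methyl carbon, C-3 to C-5 oxygenated carbons, C-6 gem-dimethyl carbon, C-7 and C-8 the other cyclobutane carbons, C-9 methyl-bearing alkene carbon. Carbon inputs other than 1 (methyl vinyl ketone, prenyl chloride, MeZnCl, angelic acid, 3-methylbutanoic anhydride) are commercial reagents and appear under "Reagents that add atoms".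

**Route**

Step 1
Reactants: 1 2-methylpent-4-enal (racemic)
Product: 2 5,5-dimethoxy-4-methylpent-1-ene
Conditions: HC(OMe)3, p-TsOH·H2O (cat.), MeOH, 23 °C
Reagents that add atoms: trimethyl orthoformate, COC(OC)OC
Why: Acid-catalysed acetalisation masks this formyl carbon (the later C-3), so that the aldehyde made in step 2 is the only one that can form an enamine in step 3.

Step 2
Reactants: 2 5,5-dimethoxy-4-methylpent-1-ene
Product: 4 4,4-dimethoxy-3-methylbutanal, via secondary ozonide 3 (not isolated)
Conditions: O3, CH2Cl2, −78 °C; then PPh3, −78 to 23 °C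
Reagents that add atoms: ozone, [O-][O+]=O
Why: Ozonolysis of the terminal alkene with reductive work-up gives the aldehyde, the dimethyl acetal being inert to ozone and to the phosphine.

Step 3
Reactants: 4 4,4-dimethoxy-3-methylbutanal
Product: 5 (2S)-2-[(2RS)-1,1-dimethoxypropan-2-yl]-5-oxohexanal
Conditions: methyl vinyl ketone (1.5 equiv), (S)-2-[methoxy(diphenyl)methyl]pyrrolidine (5 mol%), ethyl 3,4-dihydroxybenzoate (20 mol%), neat, 4 °C
Reagents that add atoms: methyl vinyl ketone, C=CC(C)=O
Why: Enamine-catalysed asymmetric Michael addition of an aldehyde to an enone: the (E)-enamine is attacked on the face away from the Ph2C(OMe) group, which should set the later C-1 as (2S) in 5, while the acetal-bearing neighbour stays an epimer mixture that is erased in step 8.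

Step 4
Reactants: 5 (2S)-2-[(2RS)-1,1-dimethoxypropan-2-yl]-5-oxohexanal
Product: 7 (4R)-4-[(2RS)-1,1-dimethoxypropan-2-yl]cyclohex-2-en-1-one, via aldol 6 (not isolated)
Conditions: LiOH·H2O (0.2 equiv), i-PrOH, 23 °C
Reagents that add atoms: none
Why: Intramolecular aldol condensation (6-(enolendo)-exo-trig closure of the methyl ketone enolate onto the aldehyde, then loss of water from aldol 6) gives the 4-substituted cyclohex-2-enone; the stereocentre should survive because ring closure outruns enolisation of the α-branched aldehyde, and it is no longer α to a carbonyl afterwards.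

Step 5
Reactants: 7 (4R)-4-[(2RS)-1,1-dimethoxypropan-2-yl]cyclohex-2-en-1-one
Product: 8 (2RS)-2-[(1R)-4-oxocyclohex-2-en-1-yl]propanal
Conditions: 1 M HCl, THF, 0 °C
Reagents that add atoms: water, O
Why: Acid-catalysed acetal hydrolysis frees the aldehyde without touching the enone or its γ-stereocentre; the epimerisable centre next to the aldehyde is already a mixture.

Step 6
Reactants: 8 (2RS)-2-[(1R)-4-oxocyclohex-2-en-1-yl]propanal
Product: 9 (4R)-4-[(2RS,3RS)-3-hydroxy-6-methylhept-5-en-2-yl]cyclohex-2-en-1-one
Conditions: prenyl chloride, activated Ba metal, THF, −78 °C; then 8, −78 °C; aq. NH4Cl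
Reagents that add atoms: prenylbarium chloride, CC(C)=CC[Ba]Cl (made in the flask from prenyl chloride, CC(C)=CCCl)
Why: Allylic barium reagents add to aldehydes through their less substituted α-carbon, so the linear prenyl carbinol is expected, and at −78 °C the aldehyde should react before the enone; the new carbinol centre is uncontrolled and is oxidised away in step 7.

Step 7
Reactants: 9 (4R)-4-[(2RS,3RS)-3-hydroxy-6-methylhept-5-en-2-yl]cyclohex-2-en-1-one
Product: 10 (4R)-4-[(2RS)-6-methyl-3-oxohept-5-en-2-yl]cyclohex-2-en-1-one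
Conditions: Dess–Martin periodinane, pyridine, CH2Cl2, 0 °C
Reagents that add atoms: none
Why: Dess–Martin oxidation buffered with pyridine is neutral enough to give the β,γ-unsaturated ketone without moving the alkene into conjugation, which would destroy the doubly activated C-4 methylene needed in step 8.

Step 8
Reactants: 10 (4R)-4-[(2RS)-6-methyl-3-oxohept-5-en-2-yl]cyclohex-2-en-1-one
Product: 14 (1R,2S,7R,8S)-2,6,6-trimethyltricyclo[5.4.0.0^2,8]undec-4-ene-3,9-dione, via lithium dienolate 11 (not isolated), via bicyclic lithium enolate 12 (not isolated), via dilithium bis-enolate 13 (not isolated)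
Conditions: LiN(SiMe3)2 (1.0 equiv), THF, −78 to −20 °C; LiN(i-Pr)2 (1.1 equiv), −78 °C; Fe(acac)3 (2.2 equiv), −78 to 0 °C; aq. NH4Cl
Reagents that add atoms: none
Why: Proposed new method: LiN(SiMe3)2 removes a proton from the doubly activated C-4 methylene to give the extended dienolate 11, whose γ-carbon C-6 adds to the enone β-carbon C-7 (intramolecular vinylogous Michael addition) and leaves the ring enolate 12; LiN(i-Pr)2 then removes the only acidic hydrogen left, at C-2 (α′ of the new cycloheptenone), and Fe(acac)3 oxidises bis-enolate 13 so that the α-keto radical formed at one enolate carbon is captured by the other, which joins C-2 to C-8. The closest known reaction types are vinylogous Michael additions of dienolates made from β,γ-unsaturated ketones and the oxidative heterocoupling of two enolates by Fe(acac)3 or copper salts, which is known in intramolecular form and also closes cyclobutanes from diester bis-enolates; running both in one flask and closing a bridged four-membered ring in this way has no direct precedent. The seven-membered ring closes by a 7-exo-trig conjugate addition in which the dienolate lies inside the new ring, and the cyclobutane by a 1,3-coupling across the six-membered ring (a 4-exo closure that gives the bicyclo[3.1.1]heptane). C-7 is set by axial attack on the enone from the side-chain face, because the four-atom tether from C-1 can only span a cis ring fusion, and C-8 and C-2 can then only be joined on that same face, so the single stereocentre C-1 of 10 controls all three new centres while both C-2 epimers of 10 converge. The step needs γ- and not α-attack of 11 (α-attack would be a 5-(enolendo)-exo-trig closure, disfavoured by the ring-closure rules for enolates), the C-8 and not the C-10 enolate of the ring ketone (12 is made regiospecifically by the conjugate addition and is not allowed to equilibrate) and an intact C-1 (the stoichiometric amide base takes only the far more acidic C-4 proton and not the γ-hydrogen of the cyclohexenone).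

Step 9
Reactants: 14 (1R,2S,7R,8S)-2,6,6-trimethyltricyclo[5.4.0.0^2,8]undec-4-ene-3,9-dione
Product: 16 (1R,2S,7R,8S)-2,6,6-trimethyl-3-oxotricyclo[5.4.0.0^2,8]undeca-4,9-dien-9-yl trifluoromethanesulfonate, via potassium enolate 15 (not isolated)
Conditions: KN(SiMe3)2, THF, −78 °C; PhNTf2, −78 to 0 °C; aq. NH4Cl
Reagents that add atoms: N-phenylbis(trifluoromethanesulfonimide), O=S(=O)(N(c1ccccc1)S(=O)(=O)C(F)(F)F)C(F)(F)F
Why: Only the C-9 ketone can enolise (C-8 is a bridgehead of the bicyclo[3.1.1]heptane, and the C-3 enone has neither α- nor γ-hydrogen), so O-sulfonylation of its potassium enolate gives a single enol triflate.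

Step 10
Reactants: 16 (1R,2S,7R,8S)-2,6,6-trimethyl-3-oxotricyclo[5.4.0.0^2,8]undeca-4,9-dien-9-yl trifluoromethanesulfonate
Product: 17 (1R,2S,7R,8R)-2,6,6,9-tetramethyltricyclo[5.4.0.0^2,8]undeca-4,9-dien-3-one
Conditions: MeZnCl, Pd(PPh3)4 (5 mol%), THF, 50 °C
Reagents that add atoms: methylzinc chloride, C[Zn]Cl
Why: Negishi cross-coupling of the enol triflate under zerovalent palladium puts the methyl group on C-9; organozinc reagents do not add to the enone, and the coupling is done before C-3 carries an allylic ester that palladium could ionise.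

Step 11
Reactants: 17 (1R,2S,7R,8R)-2,6,6,9-tetramethyltricyclo[5.4.0.0^2,8]undeca-4,9-dien-3-one
Product: 18 (1R,2S,3R,7R,8R)-2,6,6,9-tetramethyltricyclo[5.4.0.0^2,8]undeca-4,9-dien-3-ol
Conditions: (S)-2-methyl-CBS-oxazaborolidine (20 mol%), catecholborane, toluene, −78 °C; aqueous work-up
Reagents that add atoms: none
Why: Corey–Bakshi–Shibata reduction: the tricycle has an approximate mirror plane through C-3 and offers no facial bias of its own, so the catalyst decides; with the quaternary C-2 as the large and the vinylic C-4 as the small group the (S)-catalyst should give the (3R)-alcohol, and catecholborane at −78 °C reduces the enone 1,2 without hydroborating the ring alkene.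

Step 12
Reactants: 18 (1R,2S,3R,7R,8R)-2,6,6,9-tetramethyltricyclo[5.4.0.0^2,8]undeca-4,9-dien-3-ol
Product: 19 (1R,2S,3R,7R,8R)-2,6,6,9-tetramethyltricyclo[5.4.0.0^2,8]undeca-4,9-dien-3-yl (2Z)-2-methylbut-2-enoate
Conditions: angelic acid, 2,4,6-trichlorobenzoyl chloride, Et3N, toluene, 23 °C; then 18, 80 °C
Reagents that add atoms: angelic acid ((2Z)-2-methylbut-2-enoic acid), C/C=C(/C)C(=O)O
Why: Yamaguchi esterification: the mixed anhydride of angelic acid acylates the hindered allylic alcohol on heating without a nucleophilic catalyst, conditions under which the (Z)-angelate is not expected to isomerise to the tiglate.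

Step 13
Reactants: 19 (1R,2S,3R,7R,8R)-2,6,6,9-tetramethyltricyclo[5.4.0.0^2,8]undeca-4,9-dien-3-yl (2Z)-2-methylbut-2-enoate
Product: 20 (1R,2R,3R,7S,8R)-2,6,6,9-tetramethyl-11-oxotricyclo[5.4.0.0^2,8]undeca-4,9-dien-3-yl (2Z)-2-methylbut-2-enoate
Conditions: Rh2(cap)4 (dirhodium tetracaprolactamate, 1 mol%), t-BuOOH, K2CO3, CH2Cl2, 23 °C
Reagents that add atoms: tert-butyl hydroperoxide, CC(C)(C)OO
Why: Allylic C–H oxidation (the α-pinene-to-verbenone type of transformation) should take place at the ring methylene C-11, because C-8 is a bridgehead, the C-3 hydrogen is deactivated by its acyloxy group and the methyl groups are primary; it also turns the electron-rich ring alkene into an enone that will not compete in step 14.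

Step 14
Reactants: 20 (1R,2R,3R,7S,8R)-2,6,6,9-tetramethyl-11-oxotricyclo[5.4.0.0^2,8]undeca-4,9-dien-3-yl (2Z)-2-methylbut-2-enoate
Product: 21 (1R,2R,3S,4S,5S,7S,8R)-4,5-dihydroxy-2,6,6,9-tetramethyl-11-oxotricyclo[5.4.0.0^2,8]undec-9-en-3-yl (2Z)-2-methylbut-2-enoate
Conditions: K2OsO4·2H2O (5 mol%), N-methylmorpholine N-oxide, acetone–H2O, 23 °C
Reagents that add atoms: N-methylmorpholine N-oxide, C[N+]1([O-])CCOCC1; water, O
Why: Catalytic osmylation (Upjohn dihydroxylation) should pick the cis-disubstituted C4=C5 alkene over the two electron-poor trisubstituted alkenes and add on the face opposite to the allylic C-3 acyloxy group (the usual anti preference of allylic oxygen substituents), which sets C-4 and C-5 cis to each other and trans to the C-3 oxygen (4S,5S).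

Step 15
Reactants: 21 (1R,2R,3S,4S,5S,7S,8R)-4,5-dihydroxy-2,6,6,9-tetramethyl-11-oxotricyclo[5.4.0.0^2,8]undec-9-en-3-yl (2Z)-2-methylbut-2-enoate
Product: 22 (1R,2R,3S,4S,5S,7S,8R)-5-hydroxy-2,6,6,9-tetramethyl-4-[(3-methylbutanoyl)oxy]-11-oxotricyclo[5.4.0.0^2,8]undec-9-en-3-yl (2Z)-2-methylbut-2-enoate
Conditions: 3-methylbutanoic anhydride (1.1 equiv), pyridine, DMAP (cat.), CH2Cl2, −20 to 0 °C
Reagents that add atoms: 3-methylbutanoic anhydride, CC(C)CC(=O)OC(=O)CC(C)C
Why: Steric differentiation of the two hydroxyls in a DMAP-catalysed acylation: the C-5 hydroxyl is neopentylic next to the gem-dimethyl carbon C-6, so one equivalent of anhydride at low temperature should esterify only C-4.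

**Compound list**

1 | 2-methylpent-4-enal (racemic) | C=CCC(C)C=O | starting material
2 | 5,5-dimethoxy-4-methylpent-1-ene (racemic) | C=CCC(C)C(OC)OC | intermediate
3 | 3-(3,3-dimethoxy-2-methylpropyl)-1,2,4-trioxolane (secondary ozonide) | COC(OC)C(C)CC1OCOO1 | intermediate
4 | 4,4-dimethoxy-3-methylbutanal (racemic) | COC(OC)C(C)CC=O | intermediate
5 | (2S)-2-[(2RS)-1,1-dimethoxypropan-2-yl]-5-oxohexanal | O=C[C@@H](CCC(C)=O)C(C)C(OC)OC | intermediate
6 | (4S)-4-[(2RS)-1,1-dimethoxypropan-2-yl]-3-hydroxycyclohexan-1-one (aldol, carbinol epimers) | COC(OC)C(C)[C@@H]1CCC(=O)CC1O | intermediate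
7 | (4R)-4-[(2RS)-1,1-dimethoxypropan-2-yl]cyclohex-2-en-1-one | COC(OC)C(C)[C@H]1C=CC(=O)CC1 | intermediate
8 | (2RS)-2-[(1R)-4-oxocyclohex-2-en-1-yl]propanal | O=CC(C)[C@H]1C=CC(=O)CC1 | intermediate
9 | (4R)-4-[(2RS,3RS)-3-hydroxy-6-methylhept-5-en-2-yl]cyclohex-2-en-1-one | CC(C)=CCC(O)C(C)[C@H]1C=CC(=O)CC1 | intermediate
10 | (4R)-4-[(2RS)-6-methyl-3-oxohept-5-en-2-yl]cyclohex-2-en-1-one | CC(C)=CCC(=O)C(C)[C@H]1C=CC(=O)CC1 | intermediate
11 | lithium (E)-dienolate of 10 (O on C-3, C3=C4 and C5=C6 double bonds, C-2 cis to C-5) | [Li+].[O-]/C(=C/C=C(C)C)C(C)[C@H]1C=CC(=O)CC1 | intermediate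
12 | lithium C8=C9 enolate of the cis-fused bicyclic Michael adduct (C6–C7 bond formed, C-2 epimers) | [Li+].[O-]C1=C[C@H]2[C@@H](CC1)C(C)C(=O)C=CC2(C)C | intermediate
13 | dilithium bis-enolate (C8=C9–O and C2=C3–O) of the cis-fused bicycle | [Li+].[Li+].[O-]C1=C[C@H]2[C@@H](CC1)C(C)=C([O-])C=CC2(C)C | intermediate
14 | (1R,2S,7R,8S)-2,6,6-trimethyltricyclo[5.4.0.0^2,8]undec-4-ene-3,9-dione | O=C1C=CC(C)(C)[C@@H]2[C@H]3CCC(=O)[C@@H]2[C@@]13C | intermediate
15 | potassium C9=C10 enolate of 14 | [K+].O=C1C=CC(C)(C)[C@@H]2[C@H]3CC=C([O-])[C@@H]2[C@@]13C | intermediate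
16 | (1R,2S,7R,8S)-2,6,6-trimethyl-3-oxotricyclo[5.4.0.0^2,8]undeca-4,9-dien-9-yl trifluoromethanesulfonate | O=C1C=CC(C)(C)[C@@H]2[C@H]3CC=C(OS(=O)(=O)C(F)(F)F)[C@@H]2[C@@]13C | intermediate
17 | (1R,2S,7R,8R)-2,6,6,9-tetramethyltricyclo[5.4.0.0^2,8]undeca-4,9-dien-3-one | O=C1C=CC(C)(C)[C@@H]2[C@H]3CC=C(C)[C@@H]2[C@@]13C | intermediate
18 | (1R,2S,3R,7R,8R)-2,6,6,9-tetramethyltricyclo[5.4.0.0^2,8]undeca-4,9-dien-3-ol | O[C@@H]1C=CC(C)(C)[C@@H]2[C@H]3CC=C(C)[C@@H]2[C@@]13C | intermediate
19 | (1R,2S,3R,7R,8R)-2,6,6,9-tetramethyltricyclo[5.4.0.0^2,8]undeca-4,9-dien-3-yl (2Z)-2-methylbut-2-enoate | C/C=C(/C)C(=O)O[C@@H]1C=CC(C)(C)[C@@H]2[C@H]3CC=C(C)[C@@H]2[C@@]13C | intermediate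
20 | (1R,2R,3R,7S,8R)-2,6,6,9-tetramethyl-11-oxotricyclo[5.4.0.0^2,8]undeca-4,9-dien-3-yl (2Z)-2-methylbut-2-enoate | C/C=C(/C)C(=O)O[C@@H]1C=CC(C)(C)[C@@H]2[C@H]3C(=O)C=C(C)[C@@H]2[C@@]13C | intermediate
21 | (1R,2R,3S,4S,5S,7S,8R)-4,5-dihydroxy-2,6,6,9-tetramethyl-11-oxotricyclo[5.4.0.0^2,8]undec-9-en-3-yl (2Z)-2-methylbut-2-enoate | C/C=C(/C)C(=O)O[C@@H]1[C@@H](O)[C@@H](O)C(C)(C)[C@@H]2[C@H]3C(=O)C=C(C)[C@@H]2[C@@]13C | intermediate
22 | (1R,2R,3S,4S,5S,7S,8R)-5-hydroxy-2,6,6,9-tetramethyl-4-[(3-methylbutanoyl)oxy]-11-oxotricyclo[5.4.0.0^2,8]undec-9-en-3-yl (2Z)-2-methylbut-2-enoate (CNP0251293.1) | C/C=C(/C)C(=O)O[C@@H]1[C@@H](OC(=O)CC(C)C)[C@@H](O)C(C)(C)[C@@H]2[C@H]3C(=O)C=C(C)[C@@H]2[C@@]13C | target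

**Step count and risks**

Total steps: 15. Longest linear sequence: 15 steps (1 to 22).

Steps most likely to fail:

1. Step 8 (proposed new method). What may go wrong: the dienolate may form as the geometric isomer with C-2 trans to C-5 on the C3–C4 enolate bond, which cannot reach C-7 and may not isomerise fast enough. The bis-enolate may also be oxidised to hydroxylated or dimeric material before the strained four-membered ring closes. Fallback with known reaction types, from 10 back to 14: the dienolate addition is run alone (LiN(SiMe3)2, THF) and the ring enolate is trapped with Me3SiCl to give the silyl enol ether F1. N-Bromosuccinimide in THF at −78 °C converts this into the C-8 bromo ketone F2; bromine should enter on the face away from the seven-membered ring, and the centre can also epimerise. KN(SiMe3)2 in THF then forms the C-2 enolate, which displaces bromide in an intramolecular enolate alkylation (4-exo-tet, the established way to close bicyclo[3.1.1]heptanones by 1,3-alkylation) and gives 14. O-Alkylation is not a competitor there because it would place a bridgehead enol ether in the ring system.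

2. Step 11. What may go wrong: hydride delivery to the wrong face if the catalyst does not tell the quaternary C-2 side from the alkene side clearly, or partial 1,4-reduction. Fallback from 17 to 19: Luche reduction (NaBH4, CeCl3·7H2O, MeOH, −78 °C) gives the allylic alcohol under substrate control. If the product is the (3S)-alcohol F3, Mitsunobu esterification with angelic acid (PPh3, diisopropyl azodicarboxylate, toluene) inverts C-3 and gives angelate 19 directly; any (3R)-alcohol formed is 18 itself.

3. Step 6. What may go wrong: bonding through the γ-carbon of the prenyl metal (giving the branched 1,1-dimethylallyl carbinol), competing addition to the enone, or incomplete formation of the organobarium reagent. Fallback from 8 to 9: allylboration with pinacol allylboronate (CH2Cl2, 23 °C), which touches only the aldehyde, gives the homoallylic alcohol F4. Cross-metathesis with 2-methylbut-2-ene (second-generation Grubbs catalyst, CH2Cl2, 40 °C) then turns the terminal alkene into the prenyl group and gives 9.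

**Further compounds**

F1 | step 8 | trimethylsilyl enol ether (C8=C9–OSiMe3) of the cis-fused bicyclic Michael adduct | C[Si](C)(C)OC1=C[C@H]2[C@@H](CC1)C(C)C(=O)C=CC2(C)C
F2 | step 8 | C-8 bromo ketone of the cis-fused bicyclic Michael adduct | BrC1C(=O)CC[C@H]2C(C)C(=O)C=CC(C)(C)[C@@H]12
F3 | step 11 | (1R,2S,3S,7R,8R)-2,6,6,9-tetramethyltricyclo[5.4.0.0^2,8]undeca-4,9-dien-3-ol | O[C@H]1C=CC(C)(C)[C@@H]2[C@H]3CC=C(C)[C@@H]2[C@@]13C
F4 | step 6 | (4R)-4-[(2RS,3RS)-3-hydroxyhex-5-en-2-yl]cyclohex-2-en-1-one | C=CCC(O)C(C)[C@H]1C=CC(=O)CC1
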